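## Retrosynthetic overview

1. Atom labels in the comments follow guaiane numbering: C4 tertiary carbinol, C5 ring-fusion CH, C6 CH–OH, C7 CH–iPr, C8 CH–O-aroyl, C1=C10 alkene. The target comes from acylation of the C8–OH of a C6-O-silyl triol; the C7–H/C8–OH pair comes from anti hydroboration of a C7=C8 alkene.
2. The seven-membered ring is formed last, by an intermolecular rhodium-catalysed [5+2] cycloaddition of 3-methylbut-1-yne with a ring-fused siloxy vinylcyclopropane. This makes C6–C7, C8–C9 and the C1=C10 alkene in one step and carries C4, C5 and C6 over unchanged.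
3. The vinylcyclopropane comes from MeMgBr addition to a bicyclo[3.1.0]hexan-2-one, anti to the cyclopropane (sets C4).
4. The five-membered ring and the cyclopropane are formed first, together, by enantioselective intramolecular cyclopropanation of a diazoketone onto an (E)-silyl dienol ether (sets C5 and C6).
5. The diazoketone is built from 3-methylbut-2-enal, cyclohexylamine and N-methoxy-N-methylprop-2-enamide.

The tBu-box enantiomer in step 6 is the one that gives the (1S,5R,6S) ketone 12.

## Route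

Step 1
Reactants: 1 3-methylbut-2-enal; 2 cyclohexylamine
Product: 3 (1E)-N-cyclohexyl-3-methylbut-2-en-1-imine
Conditions: MgSO4, Et2O, 0 °C to rt
Reagents that add atoms: none
Why: Imine condensation of an unhindered aldehyde with a primary amine, driven by removal of water.

Step 2
Reactants: 3 (1E)-N-cyclohexyl-3-methylbut-2-en-1-imine; 4 N-methoxy-N-methylprop-2-enamide
Product: 7 4-formyl-N-methoxy-N,5-dimethylhex-4-enamide, via Michael-adduct imine 5 (not isolated), via deconjugated aldehyde 6 (not isolated)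
Conditions: LiN(iPr)2, THF, −78 °C; 4, −78 to −30 °C; sat. NH4Cl; 1 M aq. oxalic acid, THF, rt; DBU (cat.), CH2Cl2, rt
Reagents that add atoms: water, O
Why: Michael addition of the metalated α,β-unsaturated aldimine (Stork metalloenamine chemistry), which reacts kinetically at its α-carbon; imine hydrolysis and base-mediated reconjugation then give the tetrasubstituted enal.

Step 3
Reactants: 7 4-formyl-N-methoxy-N,5-dimethylhex-4-enamide
Product: 8 (4E)-4-({[tert-butyl(dimethyl)silyl]oxy}methylidene)-N-methoxy-N,5-dimethylhex-5-enamide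
Conditions: TBSOTf, Et3N, CH2Cl2, −78 to 0 °C
Reagents that add atoms: tert-butyldimethylsilyl trifluoromethanesulfonate, CC(C)(C)[Si](C)(C)OS(=O)(=O)C(F)(F)F
Why: Vinylogous (γ) soft enolisation to a silyl dienol ether; the enal reacts from its s-trans conformer, so oxygen ends up trans to the isopropenyl group (E), and the Weinreb amide cannot enolise under these conditions.

Step 4
Reactants: 8 (4E)-4-({[tert-butyl(dimethyl)silyl]oxy}methylidene)-N-methoxy-N,5-dimethylhex-5-enamide
Product: 9 (5E)-5-({[tert-butyl(dimethyl)silyl]oxy}methylidene)-6-methylhept-6-en-2-one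
Conditions: MeMgBr, THF, 0 °C; sat. NH4Cl
Reagents that add atoms: methylmagnesium bromide, C[Mg]Br
Why: Weinreb ketone synthesis; the chelated tetrahedral adduct stops at the methyl ketone and the base-stable silyl dienol ether is untouched.

Step 5
Reactants: 9 (5E)-5-({[tert-butyl(dimethyl)silyl]oxy}methylidene)-6-methylhept-6-en-2-one
Product: 11 (5E)-5-({[tert-butyl(dimethyl)silyl]oxy}methylidene)-1-diazo-6-methylhept-6-en-2-one, via trifluoroacetyl diketone 10 (not isolated)
Conditions: LiN(SiMe3)2, THF, −78 °C; CF3CO2CH2CF3; sat. NH4Cl; then MsN3, Et3N, H2O, MeCN, rt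
Reagents that add atoms: methanesulfonyl azide, CS(=O)(=O)N=[N+]=[N-]
Why: Danheiser detrifluoroacetylative diazo transfer (Regitz type); kinetic enolisation on the methyl side places the diazo group at the chain end under purely basic conditions that the silyl dienol ether tolerates.

Step 6
Reactants: 11 (5E)-5-({[tert-butyl(dimethyl)silyl]oxy}methylidene)-1-diazo-6-methylhept-6-en-2-one
Product: 12 (1S,5R,6S)-6-{[tert-butyl(dimethyl)silyl]oxy}-5-(prop-1-en-2-yl)bicyclo[3.1.0]hexan-2-one
Conditions: Cu(MeCN)4PF6 (5 mol %), tBu-box (6 mol %, the enantiomer that delivers 12), CH2Cl2, 40 °C, slow addition of 11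
Reagents that add atoms: none
Why: Enantioselective intramolecular carbenoid cyclopropanation (monovalent copper–bis(oxazoline)); the carbene adds stereospecifically to the proximal electron-rich enol ether alkene, so the (E)-geometry puts the silyloxy group endo, and the ligand chooses the alkene face, setting C5, C1 and C6 together.

Step 7
Reactants: 12 (1S,5R,6S)-6-{[tert-butyl(dimethyl)silyl]oxy}-5-(prop-1-en-2-yl)bicyclo[3.1.0]hexan-2-one
Product: 13 (1S,2S,5R,6S)-6-{[tert-butyl(dimethyl)silyl]oxy}-2-methyl-5-(prop-1-en-2-yl)bicyclo[3.1.0]hexan-2-ol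
Conditions: MeMgBr, THF, −78 to 0 °C; sat. NH4Cl
Reagents that add atoms: methylmagnesium bromide, C[Mg]Br
Why: Grignard 1,2-addition from the face anti to the cyclopropane (the endo silyloxy group blocks the other face), so the new C4–OH is cis to the cyclopropane carbon that becomes C6.

Step 8
Reactants: 13 (1S,2S,5R,6S)-6-{[tert-butyl(dimethyl)silyl]oxy}-2-methyl-5-(prop-1-en-2-yl)bicyclo[3.1.0]hexan-2-ol; 14 3-methylbut-1-yne
Product: 15 (1S,8S,8aS)-8-{[tert-butyl(dimethyl)silyl]oxy}-1,4-dimethyl-7-(propan-2-yl)-1,2,3,5,8,8a-hexahydroazulen-1-ol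
Conditions: [Rh(CO)2Cl]2 (5 mol %), 14 (5 equiv), ClCH2CH2Cl, 70 °C, sealed tube
Reagents that add atoms: none
Why: Proposed new method: the closest known reaction is the Wender rhodium-catalysed intermolecular vinylcyclopropane–alkyne [5+2] cycloaddition of 1-alkyl- and 1-alkoxy-vinylcyclopropanes, here extended to a ring-fused siloxy vinylcyclopropane; monovalent rhodium should insert into the external, donor-weakened C1–C6 bond (cleaving the ring-fusion bond would give a bridged metallacycle), the alkyne inserts at the allyl terminus with its bulky isopropyl end distal to the forming C8–C9 bond, and reductive elimination forms C6–C7 with retention, so the endo silyloxy group becomes the C6 centre trans to H5 while C4 and C5 are untouched.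

Step 9
Reactants: 15 (1S,8S,8aS)-8-{[tert-butyl(dimethyl)silyl]oxy}-1,4-dimethyl-7-(propan-2-yl)-1,2,3,5,8,8a-hexahydroazulen-1-ol
Product: 17 (1S,6S,7R,8R,8aS)-8-{[tert-butyl(dimethyl)silyl]oxy}-1,4-dimethyl-7-(propan-2-yl)-1,2,3,5,6,7,8,8a-octahydroazulene-1,6-diol, via 9-BBN alkylborane 16 (not isolated)
Conditions: 9-BBN (3 equiv), THF, 0 to 60 °C; then NaOH, H2O2, 0 °C to rt
Reagents that add atoms: hydrogen peroxide, OO
Why: Hydroboration–oxidation; the dialkylborane ignores the tetrasubstituted alkene and cannot cyclise onto it, puts boron on the less substituted C8 and adds anti to the bulky allylic silyloxy group (Still–Barrish-type induction), so H7 and the C8–OH both land on the face opposite the C6–O bond, and oxidation proceeds with retention.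

Step 10
Reactants: 18 4-hydroxybenzoic acid
Product: 20 4-{[tert-butyl(dimethyl)silyl]oxy}benzoic acid, via bis-silylated benzoate 19 (not isolated)
Conditions: TBSCl (2.5 equiv), imidazole, DMF, rt; then K2CO3, THF/MeOH/H2O, rt; 1 M HCl to pH 4
Reagents that add atoms: tert-butyldimethylsilyl chloride, CC(C)(C)[Si](C)(C)Cl
Why: Exhaustive silylation followed by selective mild-base cleavage of the much more labile silyl ester, a standard phenol protection.

Step 11
Reactants: 17 (1S,6S,7R,8R,8aS)-8-{[tert-butyl(dimethyl)silyl]oxy}-1,4-dimethyl-7-(propan-2-yl)-1,2,3,5,6,7,8,8a-octahydroazulene-1,6-diol; 20 4-{[tert-butyl(dimethyl)silyl]oxy}benzoic acid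
Product: 21 (1S,6S,7R,8R,8aS)-8-{[tert-butyl(dimethyl)silyl]oxy}-1-hydroxy-1,4-dimethyl-7-(propan-2-yl)-1,2,3,5,6,7,8,8a-octahydroazulen-6-yl 4-{[tert-butyl(dimethyl)silyl]oxy}benzoate
Conditions: DCC, DMAP, CH2Cl2, rt
Reagents that add atoms: none
Why: Steglich esterification; only the secondary C8–OH is acylated because the C4–OH is tertiary and the C6–OH is silylated.

Step 12
Reactants: 21 (1S,6S,7R,8R,8aS)-8-{[tert-butyl(dimethyl)silyl]oxy}-1-hydroxy-1,4-dimethyl-7-(propan-2-yl)-1,2,3,5,6,7,8,8a-octahydroazulen-6-yl 4-{[tert-butyl(dimethyl)silyl]oxy}benzoate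
Product: 22 (1S,6S,7S,8R,8aS)-1,8-dihydroxy-1,4-dimethyl-7-(propan-2-yl)-1,2,3,5,6,7,8,8a-octahydroazulen-6-yl 4-hydroxybenzoate
Conditions: HF·pyridine, pyridine, THF, 0 °C to rt
Reagents that add atoms: none
Why: Fluoride-mediated desilylation removes the aryl and the secondary silyl ether in one operation; the buffered, non-basic medium avoids acyl migration to the trans-1,3-related C6–OH.

## Compound list

1 | 3-methylbut-2-enal | CC(C)=CC=O | starting material
2 | cyclohexylamine | NC1CCCCC1 | starting material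
3 | (1E)-N-cyclohexyl-3-methylbut-2-en-1-imine | CC(C)=C/C=N/C1CCCCC1 | intermediate
4 | N-methoxy-N-methylprop-2-enamide | C=CC(=O)N(C)OC | starting material
5 | 4-[(E)-(cyclohexylimino)methyl]-N-methoxy-N,5-dimethylhex-5-enamide (racemic, Michael-adduct imine) | C=C(C)C(/C=N/C1CCCCC1)CCC(=O)N(C)OC | intermediate
6 | 4-formyl-N-methoxy-N,5-dimethylhex-5-enamide (racemic, deconjugated aldehyde) | C=C(C)C(C=O)CCC(=O)N(C)OC | intermediate
7 | 4-formyl-N-methoxy-N,5-dimethylhex-4-enamide | CC(C)=C(C=O)CCC(=O)N(C)OC | intermediate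
8 | (4E)-4-({[tert-butyl(dimethyl)silyl]oxy}methylidene)-N-methoxy-N,5-dimethylhex-5-enamide | C=C(C)/C(=C/O[Si](C)(C)C(C)(C)C)CCC(=O)N(C)OC | intermediate
9 | (5E)-5-({[tert-butyl(dimethyl)silyl]oxy}methylidene)-6-methylhept-6-en-2-one | C=C(C)/C(=C/O[Si](C)(C)C(C)(C)C)CCC(C)=O | intermediate
10 | (7E)-7-({[tert-butyl(dimethyl)silyl]oxy}methylidene)-1,1,1-trifluoro-8-methylnon-8-ene-2,4-dione (trifluoroacetyl diketone) | C=C(C)/C(=C/O[Si](C)(C)C(C)(C)C)CCC(=O)CC(=O)C(F)(F)F | intermediate
11 | (5E)-5-({[tert-butyl(dimethyl)silyl]oxy}methylidene)-1-diazo-6-methylhept-6-en-2-one | C=C(C)/C(=C/O[Si](C)(C)C(C)(C)C)CCC(=O)C=[N+]=[N-] | intermediate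
12 | (1S,5R,6S)-6-{[tert-butyl(dimethyl)silyl]oxy}-5-(prop-1-en-2-yl)bicyclo[3.1.0]hexan-2-one | C=C(C)[C@@]12CCC(=O)[C@@H]1[C@@H]2O[Si](C)(C)C(C)(C)C | intermediate
13 | (1S,2S,5R,6S)-6-{[tert-butyl(dimethyl)silyl]oxy}-2-methyl-5-(prop-1-en-2-yl)bicyclo[3.1.0]hexan-2-ol | C=C(C)[C@@]12CC[C@](C)(O)[C@@H]1[C@@H]2O[Si](C)(C)C(C)(C)C | intermediate
14 | 3-methylbut-1-yne | CC(C)C#C | starting material
15 | (1S,8S,8aS)-8-{[tert-butyl(dimethyl)silyl]oxy}-1,4-dimethyl-7-(propan-2-yl)-1,2,3,5,8,8a-hexahydroazulen-1-ol | CC1=C2CC[C@](C)(O)[C@@H]2[C@H](O[Si](C)(C)C(C)(C)C)C(C(C)C)=CC1 | intermediate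
16 | 9-BBN alkylborane of 15 (9-borabicyclo[3.3.1]nonan-9-yl group on C8, same configuration as 17) | CC1=C2CC[C@](C)(O)[C@@H]2[C@H](O[Si](C)(C)C(C)(C)C)[C@H](C(C)C)[C@@H](B2C3CCCC2CCC3)C1 | intermediate
17 | (1S,6S,7R,8R,8aS)-8-{[tert-butyl(dimethyl)silyl]oxy}-1,4-dimethyl-7-(propan-2-yl)-1,2,3,5,6,7,8,8a-octahydroazulene-1,6-diol | CC1=C2CC[C@](C)(O)[C@@H]2[C@H](O[Si](C)(C)C(C)(C)C)[C@H](C(C)C)[C@@H](O)C1 | intermediate
18 | 4-hydroxybenzoic acid | OC(=O)c1ccc(O)cc1 | starting material
19 | tert-butyl(dimethyl)silyl 4-{[tert-butyl(dimethyl)silyl]oxy}benzoate (bis-silylated benzoate) | CC(C)(C)[Si](C)(C)OC(=O)c1ccc(O[Si](C)(C)C(C)(C)C)cc1 | intermediate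
20 | 4-{[tert-butyl(dimethyl)silyl]oxy}benzoic acid | OC(=O)c1ccc(O[Si](C)(C)C(C)(C)C)cc1 | intermediate
21 | (1S,6S,7R,8R,8aS)-8-{[tert-butyl(dimethyl)silyl]oxy}-1-hydroxy-1,4-dimethyl-7-(propan-2-yl)-1,2,3,5,6,7,8,8a-octahydroazulen-6-yl 4-{[tert-butyl(dimethyl)silyl]oxy}benzoate | CC1=C2CC[C@](C)(O)[C@@H]2[C@H](O[Si](C)(C)C(C)(C)C)[C@H](C(C)C)[C@@H](OC(=O)c2ccc(O[Si](C)(C)C(C)(C)C)cc2)C1 | intermediate
22 | (1S,6S,7S,8R,8aS)-1,8-dihydroxy-1,4-dimethyl-7-(propan-2-yl)-1,2,3,5,6,7,8,8a-octahydroazulen-6-yl 4-hydroxybenzoate (CNP0392039.1) | CC1=C2CC[C@](C)(O)[C@@H]2[C@H](O)[C@H](C(C)C)[C@@H](OC(=O)c2ccc(O)cc2)C1 | target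

## Step count and risks

Total step count: 12. Longest linear sequence: 11 (steps 1 to 9, 11 and 12; step 10 is a one-step side branch).

**Step 8 (highest risk).** An intermolecular [5+2] on a trisubstituted, ring-fused siloxy vinylcyclopropane is unprecedented. It may be slow, may divert by β-hydride elimination to ring-opened dienes, or may give the wrong alkyne regiochemistry. The fallback takes the isopropyl group out of the cycloaddition and brings it in afterwards by cross-coupling. It sets out from 13, which is combined under the same [Rh(CO)2Cl]2 catalysis with ethynyltrimethylsilane, a small and well-behaved partner whose bulky silyl end is expected at C7, to give (1S,8S,8aS)-8-{[tert-butyl(dimethyl)silyl]oxy}-1,4-dimethyl-7-(trimethylsilyl)-1,2,3,5,8,8a-hexahydroazulen-1-ol F1. Ipso-iododesilylation with NIS in MeCN at 0 °C then gives (1S,8S,8aS)-8-{[tert-butyl(dimethyl)silyl]oxy}-7-iodo-1,4-dimethyl-1,2,3,5,8,8a-hexahydroazulen-1-ol F2. Negishi coupling of F2 with iPrZnBr (Pd(OAc)2, CPhos, THF, rt) comes back to the route at 15.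

**Step 6.** The enantioselectivity of the copper carbenoid on a silyl dienol ether is untested, and ylide or dihydrofuran pathways could compete. The fallback generates the same α-oxo carbene without a diazo compound and with a different chiral metal. It sets out from 8, whose Weinreb amide is reduced (iBu2AlH, THF, −78 °C) to (4E)-4-({[tert-butyl(dimethyl)silyl]oxy}methylidene)-5-methylhex-5-enal F3. Colvin homologation (TMSCHN2, LiN(iPr)2, THF, −78 to 0 °C) gives the terminal alkyne tert-butyl{[(1E)-2-(but-3-yn-1-yl)-3-methylbuta-1,3-dien-1-yl]oxy}dimethylsilane F4. Oxidative catalysis with monovalent gold (DTBM-SEGPHOS(AuCl)2 of the required handedness, AgNTf2, 8-methylquinoline N-oxide, ClCH2CH2Cl) then oxidises the alkyne to the α-oxo gold carbene, which cyclopropanates the enol ether and comes back to the route at 12.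

**Step 2.** The metalated imine could add through its γ-carbon or attack the amide carbonyl instead of giving clean α-Michael addition. The fallback replaces the Michael acceptor by an alkyl halide, for which α-alkylation of such anions is well established. It sets out from 3, which is deprotonated with LiN(iPr)2 and alkylated with 3-bromo-1,1,1-triethoxypropane to give (1E)-N-cyclohexyl-5,5,5-triethoxy-2-(prop-1-en-2-yl)pentan-1-imine F5. Aqueous oxalic acid followed by catalytic DBU hydrolyses the imine and the orthoester and reconjugates to ethyl 4-formyl-5-methylhex-4-enoate F6. TBSOTf and Et3N give ethyl (4E)-4-({[tert-butyl(dimethyl)silyl]oxy}methylidene)-5-methylhex-5-enoate F7, and MeNH(OMe)·HCl with iPrMgCl in THF at −20 °C converts the ester into the Weinreb amide, coming back to the route at 8.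

## Further compounds

F1 | step 8 | (1S,8S,8aS)-8-{[tert-butyl(dimethyl)silyl]oxy}-1,4-dimethyl-7-(trimethylsilyl)-1,2,3,5,8,8a-hexahydroazulen-1-ol | CC1=C2CC[C@](C)(O)[C@@H]2[C@H](O[Si](C)(C)C(C)(C)C)C([Si](C)(C)C)=CC1
F2 | step 8 | (1S,8S,8aS)-8-{[tert-butyl(dimethyl)silyl]oxy}-7-iodo-1,4-dimethyl-1,2,3,5,8,8a-hexahydroazulen-1-ol | CC1=C2CC[C@](C)(O)[C@@H]2[C@H](O[Si](C)(C)C(C)(C)C)C(I)=CC1
F3 | step 6 | (4E)-4-({[tert-butyl(dimethyl)silyl]oxy}methylidene)-5-methylhex-5-enal | C=C(C)/C(=C/O[Si](C)(C)C(C)(C)C)CCC=O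
F4 | step 6 | tert-butyl{[(1E)-2-(but-3-yn-1-yl)-3-methylbuta-1,3-dien-1-yl]oxy}dimethylsilane | C=C(C)/C(=C/O[Si](C)(C)C(C)(C)C)CCC#C
F5 | step 2 | (1E)-N-cyclohexyl-5,5,5-triethoxy-2-(prop-1-en-2-yl)pentan-1-imine (racemic) | C=C(C)C(/C=N/C1CCCCC1)CCC(OCC)(OCC)OCC
F6 | step 2 | ethyl 4-formyl-5-methylhex-4-enoate | CCOC(=O)CCC(C=O)=C(C)C
F7 | step 2 | ethyl (4E)-4-({[tert-butyl(dimethyl)silyl]oxy}methylidene)-5-methylhex-5-enoate | C=C(C)/C(=C/O[Si](C)(C)C(C)(C)C)CCC(=O)OCC
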